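**Assumption:** formaldehyde (8) is used as monomer cracked from paraformaldehyde; the side-chain alkene is Z (ester carbonyl cis to the C3 methyl), as the SMILES states.

## Retrosynthetic overview

1. Target 15 ⇐ ring contraction of the trans-3-triflyloxy-4-acyloxy-2,2-dimethylchroman 14: the ring oxygen shifts from C2 to C3, the pyran becomes the dihydrofuran and the isopropenyl group is unveiled.
2. 14 ⇐ (3R,4R)-chromene oxide 6 + acid 12 (C4–O ester bond by epoxide opening with inversion), both events in one flask.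
3. 6 ⇐ chromene 5 (asymmetric epoxidation) ⇐ 4 ⇐ 3 ⇐ resorcinol 1 + 3-methylbut-2-enal 2 (then O-methylation and C6 acetylation).
4. 12 ⇐ methyl but-2-ynoate 7 + formaldehyde 8 (syn-hydroalumination/hydroxymethylation fixes Z), then saponification and acetylation.
5. Ring order: benzene ring bought; pyran ring first (step 1); oxirane (step 4); dihydrofuran ring last, made from the pyran ring (step 8).

## Route

Step 1
Reactants: 1 resorcinol; 2 3-methylbut-2-enal
Product: 3 2,2-dimethyl-2H-chromen-7-ol
Conditions: pyridine, 140 °C, sealed tube (1 in two-fold excess)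
Reagents that add atoms: none
Why: Base-mediated chromenylation (aldol-type C-alkylation at C4 of resorcinol, dehydration to the ortho-quinone methide, oxa-6π ring closure) builds the 2,2-dimethylpyran ring, attack para to one OH rather than at the flanked C2 giving the 7-hydroxy isomer and excess resorcinol limiting double annulation.

Step 2
Reactants: 3 2,2-dimethyl-2H-chromen-7-ol
Product: 4 7-methoxy-2,2-dimethyl-2H-chromene
Conditions: MeI, K2CO3, acetone, reflux
Reagents that add atoms: iodomethane, CI
Why: Williamson O-methylation of the only acidic OH; nothing else in 3 is alkylated under carbonate conditions.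

Step 3
Reactants: 4 7-methoxy-2,2-dimethyl-2H-chromene
Product: 5 1-(7-methoxy-2,2-dimethyl-2H-chromen-6-yl)ethanone
Conditions: Ac2O (1.2 equiv), Sc(OTf)3 (5 mol %), MeNO2, 0 °C → rt
Reagents that add atoms: acetic anhydride, CC(=O)OC(C)=O
Why: Friedel–Crafts acylation goes to C6, which is para to the ring oxygen, ortho to OMe and unhindered (C8 is flanked by two oxygens), and the catalytic metal triflate avoids the stoichiometric strong Lewis acid that would dimerise the acid-sensitive chromene.

Step 4
Reactants: 5 1-(7-methoxy-2,2-dimethyl-2H-chromen-6-yl)ethanone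
Product: 6 1-[(3R,4R)-3,4-epoxy-7-methoxy-2,2-dimethyl-3,4-dihydro-2H-chromen-6-yl]ethanone
Conditions: (R,R)-Mn(salen)Cl (5 mol %; salen = N,N'-bis(3,5-di-tert-butylsalicylidene)-1,2-cyclohexanediaminate), mCPBA (2 equiv), NMO (5 equiv), CH2Cl2, −78 °C; cold aq NaOH quench, used at once
Reagents that add atoms: 3-chloroperoxybenzoic acid (mCPBA), OOC(=O)c1cccc(Cl)c1
Why: Jacobsen–Katsuki epoxidation, for which cis-configured 2,2-dimethylchromenes are the best substrate class, delivers oxygen to one face of the alkene and sets both stereocentres as 3R,4R (≥95 % ee expected with the R,R catalyst), the anhydrous low-temperature variant sparing the hydrolysis-prone benzylic epoxide and the methyl ketone.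

Step 5
Reactants: 7 methyl but-2-ynoate; 8 formaldehyde
Product: 10 methyl (2Z)-2-(hydroxymethyl)but-2-enoate, via alkenylalane 9 (not isolated)
Conditions: i-Bu2AlH (1.1 equiv), NMO (1.1 equiv), THF, 0 °C; then CH2O (gas), −20 °C → rt; 1 M HCl
Reagents that add atoms: none
Why: Regio- and syn-selective conjugate hydroalumination of the ynoate (H to C3, Al to C2) gives the α-alumino enoate 9, which adds to formaldehyde with retention so that the C3 methyl ends cis to the ester (Z), a reductive Morita–Baylis–Hillman-type hydroxymethylation.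

Step 6
Reactants: 10 methyl (2Z)-2-(hydroxymethyl)but-2-enoate
Product: 11 (2Z)-2-(hydroxymethyl)but-2-enoic acid
Conditions: LiOH (1.5 equiv), THF/H2O 3:1, 0 °C; then 1 M HCl to pH 2
Reagents that add atoms: lithium hydroxide, [Li+].[OH-]
Why: Saponification of the unhindered methyl ester, run cold to avoid Z→E isomerisation through reversible conjugate addition.

Step 7
Reactants: 11 (2Z)-2-(hydroxymethyl)but-2-enoic acid
Product: 12 (2Z)-2-[(acetyloxy)methyl]but-2-enoic acid
Conditions: AcCl (3 equiv), CH2Cl2, 0 °C → rt; then H2O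
Reagents that add atoms: acetyl chloride, CC(Cl)=O
Why: O-acetylation of the primary allylic alcohol with the acid chloride alone (any mixed anhydride is hydrolysed in the work-up) avoids nucleophilic amines that could scramble the alkene geometry by allylic (SN2′) substitution of the new acetate.

Step 8
Reactants: 6 1-[(3R,4R)-3,4-epoxy-7-methoxy-2,2-dimethyl-3,4-dihydro-2H-chromen-6-yl]ethanone; 12 (2Z)-2-[(acetyloxy)methyl]but-2-enoic acid
Product: 15 (2R,3S)-5-acetyl-6-methoxy-2-(prop-1-en-2-yl)-2,3-dihydro-1-benzofuran-3-yl (2Z)-2-[(acetyloxy)methyl]but-2-enoate, via trans-hydroxy ester 13 (not isolated), via 3-O-triflate 14 (not isolated)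
Conditions: 12 (1.05 equiv), 2,6-di-tert-butyl-4-methylpyridine (DTBMP, 0.2 equiv), 4 Å MS, CH2Cl2, 0 °C → rt; then DTBMP (2.5 equiv), Tf2O (1.15 equiv), −78 → 0 °C
Reagents that add atoms: none
Why: Proposed new method: a one-flask acyloxylative ring contraction of a chromene oxide in which (i) the buffered acid/carboxylate pair opens the para-alkoxy-activated benzylic C4–O bond of 6 from the back (inversion, which sets C3 of the target as S) to give the trans hydroxy ester 13, whose two substituents sit diequatorial because the diaxial form puts the C4 oxygen syn-axial to a C2 methyl, and (ii) Tf2O turns the neopentyl-type 3-OH into triflate 14, whose C3–O bond is antiperiplanar to the ring C2–O1 bond but gauche to the ester, so that the ring oxygen and not the ester carbonyl displaces triflate from the back (inversion, which sets C2 as R) to give a bridged aryloxiranium ion that opens at the tertiary carbon and loses a methyl proton to the hindered base, contracting the pyran to the dihydrofuran with the isopropenyl group in place; the closest known reaction types are the sulfonate-triggered ring contraction of 2,2-dimethylchroman-3-ols to 2-isopropenyl-2,3-dihydrobenzofurans and the ring-oxygen migration of equatorial pyranoside 2-triflates, neither shown with a vicinal trans-acyloxy group or coupled to epoxide acyloxylation.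

## Compound list

1 | resorcinol | Oc1cccc(O)c1 | starting material
2 | 3-methylbut-2-enal | CC(C)=CC=O | starting material
3 | 2,2-dimethyl-2H-chromen-7-ol | CC1(C)C=Cc2ccc(O)cc2O1 | intermediate
4 | 7-methoxy-2,2-dimethyl-2H-chromene | COc1ccc2C=CC(C)(C)Oc2c1 | intermediate
5 | 1-(7-methoxy-2,2-dimethyl-2H-chromen-6-yl)ethanone | CC(=O)c1cc2C=CC(C)(C)Oc2cc1OC | intermediate
6 | 1-[(3R,4R)-3,4-epoxy-7-methoxy-2,2-dimethyl-3,4-dihydro-2H-chromen-6-yl]ethanone | CC1(C)Oc2cc(OC)c(C(C)=O)cc2[C@H]3O[C@@H]13 | intermediate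
7 | methyl but-2-ynoate | CC#CC(=O)OC | starting material
8 | formaldehyde | C=O | starting material
9 | methyl (2E)-2-(diisobutylalumanyl)but-2-enoate (Al cis to H, methyl cis to ester; not isolated) | C/C=C(\C(=O)OC)[Al](CC(C)C)CC(C)C | intermediate
10 | methyl (2Z)-2-(hydroxymethyl)but-2-enoate | C/C=C(\C(=O)OC)CO | intermediate
11 | (2Z)-2-(hydroxymethyl)but-2-enoic acid | C/C=C(\C(=O)O)CO | intermediate
12 | (2Z)-2-[(acetyloxy)methyl]but-2-enoic acid | C/C=C(\C(=O)O)COC(C)=O | intermediate
13 | (3R,4S)-6-acetyl-3-hydroxy-7-methoxy-2,2-dimethyl-3,4-dihydro-2H-chromen-4-yl (2Z)-2-[(acetyloxy)methyl]but-2-enoate (trans; not isolated) | CC1(C)Oc2cc(OC)c(C(C)=O)cc2[C@H](OC(=O)/C(=C\C)COC(C)=O)[C@H]1O | intermediate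
14 | (3R,4S)-6-acetyl-7-methoxy-2,2-dimethyl-3-[(trifluoromethanesulfonyl)oxy]-3,4-dihydro-2H-chromen-4-yl (2Z)-2-[(acetyloxy)methyl]but-2-enoate (trans; not isolated) | CC1(C)Oc2cc(OC)c(C(C)=O)cc2[C@H](OC(=O)/C(=C\C)COC(C)=O)[C@H]1OS(=O)(=O)C(F)(F)F | intermediate
15 | (2R,3S)-5-acetyl-6-methoxy-2-(prop-1-en-2-yl)-2,3-dihydro-1-benzofuran-3-yl (2Z)-2-[(acetyloxy)methyl]but-2-enoate (2,3-trans) | C=C(C)[C@H]1Oc2cc(OC)c(C(C)=O)cc2[C@@H]1OC(=O)/C(=C\C)COC(C)=O | target

## Step count and risks

Total steps: 8. Longest linear sequence: 5 (steps 1, 2, 3, 4, 8); the acid branch is steps 5–7 and joins at step 8.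

**Step 8 (the proposed new step).** It can fail through ester participation from the minor diaxial conformer (cis-fused dioxolanium ion, leading to the 2,3-cis diastereomer), through aryl instead of oxygen migration, through partly cis epoxide opening, or through enol triflation of the ketone. The fallback uses known chemistry, sets out from 6 and comes back at 15. Epoxide 6 is opened with 4-methoxybenzyl alcohol (cat. Yb(OTf)3, CH2Cl2, −20 °C, inversion at C4) to give 1-[(3R,4S)-3-hydroxy-7-methoxy-4-[(4-methoxybenzyl)oxy]-2,2-dimethyl-3,4-dihydro-2H-chromen-6-yl]ethanone F1. Tf2O/2,6-lutidine converts it into its 3-O-trifluoromethanesulfonate F2, which on warming undergoes the sulfonate-triggered chromanol ring contraction, now with no participating neighbour, to 1-[(2R,3S)-6-methoxy-3-[(4-methoxybenzyl)oxy]-2-(prop-1-en-2-yl)-2,3-dihydro-1-benzofuran-5-yl]ethanone F3. DDQ (CH2Cl2/pH 7 buffer, 0 °C) removes the benzyl ether to give 1-[(2R,3S)-3-hydroxy-6-methoxy-2-(prop-1-en-2-yl)-2,3-dihydro-1-benzofuran-5-yl]ethanone F4. Acid 12 is activated with 2,4,6-trichlorobenzoyl chloride/Et3N in toluene as (2Z)-2-[(acetyloxy)methyl]but-2-enoic 2,4,6-trichlorobenzoic anhydride F5, which acylates F4 at 80 °C without DMAP (to keep the Z geometry) and gives 15.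

**Step 3 (acetylation of the acid-sensitive chromene).** Dimerisation or acylation of the styrene-type double bond may compete. The fallback sets out from 4 and comes back at 5 by masking the alkene. Hydrogenation (H2, Pd/C, EtOAc) gives 7-methoxy-2,2-dimethylchromane F6. A conventional Friedel–Crafts acetylation (AcCl, SnCl4, CH2Cl2, 0 °C) gives 1-(7-methoxy-2,2-dimethyl-3,4-dihydro-2H-chromen-6-yl)ethanone F7. DDQ in refluxing 1,4-dioxane dehydrogenates C3–C4 and returns 5.

**Step 1 (direct chromenylation of resorcinol).** Regioisomer formation and double annulation may make the yield poor. The fallback sets out from 1 and comes back at 4 (by-passing 3 and step 2). Resorcinol is condensed with 3-methylbut-2-enoic acid (MeSO3H/P2O5, 70 °C) to 7-hydroxy-2,2-dimethylchroman-4-one F8. Methylation (MeI, K2CO3, acetone) gives 7-methoxy-2,2-dimethylchroman-4-one F9. Reduction (NaBH4, MeOH) gives racemic 7-methoxy-2,2-dimethylchroman-4-ol F10, and dehydration (cat. TsOH, toluene, 80 °C) gives 4.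

Further compounds

F1 | step 8 | 1-[(3R,4S)-3-hydroxy-7-methoxy-4-[(4-methoxybenzyl)oxy]-2,2-dimethyl-3,4-dihydro-2H-chromen-6-yl]ethanone | CC1(C)Oc2cc(OC)c(C(C)=O)cc2[C@H](OCc3ccc(OC)cc3)[C@H]1O
F2 | step 8 | (3R,4S)-6-acetyl-7-methoxy-4-[(4-methoxybenzyl)oxy]-2,2-dimethyl-3,4-dihydro-2H-chromen-3-yl trifluoromethanesulfonate | CC1(C)Oc2cc(OC)c(C(C)=O)cc2[C@H](OCc3ccc(OC)cc3)[C@H]1OS(=O)(=O)C(F)(F)F
F3 | step 8 | 1-[(2R,3S)-6-methoxy-3-[(4-methoxybenzyl)oxy]-2-(prop-1-en-2-yl)-2,3-dihydro-1-benzofuran-5-yl]ethanone | C=C(C)[C@H]1Oc2cc(OC)c(C(C)=O)cc2[C@@H]1OCc3ccc(OC)cc3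
F4 | step 8 | 1-[(2R,3S)-3-hydroxy-6-methoxy-2-(prop-1-en-2-yl)-2,3-dihydro-1-benzofuran-5-yl]ethanone | C=C(C)[C@H]1Oc2cc(OC)c(C(C)=O)cc2[C@@H]1O
F5 | step 8 | (2Z)-2-[(acetyloxy)methyl]but-2-enoic 2,4,6-trichlorobenzoic anhydride | C/C=C(\C(=O)OC(=O)c1c(Cl)cc(Cl)cc1Cl)COC(C)=O
F6 | step 3 | 7-methoxy-2,2-dimethylchromane | COc1ccc2CCC(C)(C)Oc2c1
F7 | step 3 | 1-(7-methoxy-2,2-dimethyl-3,4-dihydro-2H-chromen-6-yl)ethanone | CC(=O)c1cc2CCC(C)(C)Oc2cc1OC
F8 | step 1 | 7-hydroxy-2,2-dimethylchroman-4-one | CC1(C)CC(=O)c2ccc(O)cc2O1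
F9 | step 1 | 7-methoxy-2,2-dimethylchroman-4-one | COc1ccc2C(=O)CC(C)(C)Oc2c1
F10 | step 1 | 7-methoxy-2,2-dimethylchroman-4-ol (racemic) | COc1ccc2C(O)CC(C)(C)Oc2c1
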